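At early times target was already rising in both earlier runs: 5.2% after 0.417 d in eta, 2.4% after 0.208 d in epsilon. I worked with the fraction of substrate left, not with the fraction of target made.

| setting | eta | epsilon | flask |
|---|---|---|---|
| substrate | 0.27 M | 1.1 M | 0.53 M |
| gas phase | 200 mM (held) | 200 mM (held) | 200 mM (held) |
| remark | run made earlier | run made earlier |  |
| time |  |  | 2.5 d |

| run | time / d | target / % | substrate / % |
|---|---|---|---|
| eta | 0.417 | 5.2 | 81.0 |
| eta | 0.833 | 8.1 | 66.0 |
| eta | 1.25 | 11.0 | 52.5 |
| eta | 1.67 | 14.3 | 43.4 |
| eta | 2.00 | 16.8 | 37.2 |
| eta | 2.50 | 18.2 | 27.1 |
| epsilon | 0.208 | 2.4 | 93.7 |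
| epsilon | 0.333 | 3.9 | 84.2 |
| epsilon | 0.500 | 6.5 | 78.4 |
| epsilon | 0.833 | 7.9 | 65.9 |
| epsilon | 1.67 | 15.1 | 44.7 |
| epsilon | 2.50 | 16.6 | 29.0 |

(readings scatter by 1 percentage point)

- the earlier runs were read with a standard deviation of 1 percentage point
- at the start none of the gas phase is in solution

* how much target there is at 2.5 d, in percent of the substrate charged
* the change that raises the amount of target at 2.5 d, in percent of the substrate charged most ("none" if none brings more than 2 percentage points) (dusk / midnight / none)
* amount of target at 2.5 d, in percent of the substrate charged, after midnight

- dusk: doubling the transfer coefficient of the gas phase, all else as stated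
- midnight: doubling the saturation concentration of gas phase, all else as stated

At 2.50 d, eta had 27.1% of its substrate left and epsilon 29.0%. They stood 1.9 percentage points apart, against a scatter of 1 point per reading, though epsilon was charged 4.07 times as heavily. So I expected the flask, charged between them, to leave about the same.

My crude bound from above was the substrate lost, taken from the eta reading: I put it at about 72.9% for the flask. To tighten it, I read target over substrate lost: 25.0% in eta and 23.4% in epsilon. Pooled, that was 24.2%. I carried this target share, the target standing per substrate lost, which is an apparent selectivity.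

Each run's share on its own loss gave the bracket, an estimate that carries the scatter of the readings: 18.2% above, 16.6% below, which are the last target readings of the two runs themselves. The pooled share on the mean loss gave me 17.4%.

The forecast said 17.5%, with a range of 15.5% to 19.5%, which put its value inside my bracket . Its ground was: “Target is also the same percentage in both runs”. It chose midnight, with 30% after that change, in a range of 21% to 34%.

The flask gave 18.1%, inside the bracket . The best change was midnight, which gave 27.9%, a gain of 9.8 points against 0.38 points for dusk.

    dissolved gas + target → over-reaction product (k = 2.00 × 10⁻⁴ M⁻¹ min⁻¹)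
    gas phase ⇌ dissolved gas, rate k2*(csat - [dissolved gas]) (kL = 0.0120 min⁻¹)
    substrate + dissolved gas → target (k = 7.40 × 10⁻⁴ M⁻¹ min⁻¹)
    substrate → side product (k = 2.10 × 10⁻⁴ min⁻¹)
    target ⇌ isomer of the product (K = 0.510, k = 0.00210 min⁻¹)

At 2.5 d the flask had 28% of its substrate left, and its dissolved gas stood at 0.198 M against a saturation of 200 mM. Its target share came to 25.1%, and the carried share on that loss gives 17.4%. A neighbour flask charged with 0.32 M of substrate left 28.1% at the same time. The carried share on its loss gives 17.4%. That neighbour flask held 18.2% of target.

The readings are calculated for an exercise; scatter was added.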